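## Retrosynthetic overview

1. The target is cut at the interflavan C4(upper)–C8(lower) bond. The lower unit is commercial (−)-epigallocatechin 3-O-gallate used intact (gallate already on O3); the upper unit is an epicatechin C4 electrophile.
2. The electrophile is 4β-methoxy-epicatechin. Its C4–O bond is cut back to the C4–H bond of commercial (−)-epicatechin; this C–H to C–O oxygenation is the key step.
3. To steer the oxidant to ring A, the ring B catechol is tied up as a cyclic phenylboronate, which is hydrolysed off in the work-up of the oxygenation.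
4. Ring order: no ring is built. Rings A, B and C of both units and the galloyl ring arrive preformed. C2 and C3 of both units are bought; C4 is set by the facial bias of the 3-OH and 2-aryl groups.

Assumption: the SMILES is read as (−)-epicatechin-(4β→8)-(−)-epigallocatechin 3-O-gallate (upper unit 2R,3R,4R; lower unit 2R,3R), and both monomers are bought as single enantiomers.

## Route

Step 1
Reactants: 1 (−)-epicatechin
Product: 2 (−)-epicatechin 3',4'-O-phenylboronate
Conditions: PhB(OH)2 (1.05 equiv), THF, 4 Å MS, rt, 2 h; filter, evaporate, use crude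
Reagents that add atoms: phenylboronic acid, OB(O)c1ccccc1
Why: Boronic ester condensation, in which only the ortho-dihydroxy unit of ring B can close a five-membered dioxaborole, so the mask goes on selectively and no stereocentre is touched.

Step 2
Reactants: 2 (−)-epicatechin 3',4'-O-phenylboronate
Product: 5 4β-methoxy-(−)-epicatechin, via quinone methide boronate 3 (not isolated), via 4β-methoxy boronate 4 (not isolated)
Conditions: DDQ (1.0 equiv), MeOH (10 equiv), THF/MeCN 1:4, −30 → 0 °C, 30 min; then aq. NaH2PO4 (pH 5)/EtOAc; Sephadex LH-20 (EtOH)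
Reagents that add atoms: methanol, CO
Why: Proposed new method: with the easily oxidised ring B catechol held as an electron-poor boronate, DDQ can only engage the free phloroglucinol-type ring A, whose 7-OH is para to the benzylic C4, so net hydride loss from C4 gives the ring A para-quinone methide 3, which methanol traps at C4 on the β face, anti to the α-disposed 3-OH and 2-aryl groups (C4 set as S, 3,4-trans), while the remaining pseudo-equatorial C4–H is poorly aligned for a second oxidation; the closest known reactions are the DDQ/alcohol C4-alkoxylation of per-O-benzylated flavan-3-ols and the DDQ/MeOH benzylic methoxylation of para-alkylphenols through quinone methides, neither shown on a flavan with free ring A phenols and a boron-masked catechol.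

Step 3
Reactants: 5 4β-methoxy-(−)-epicatechin; 6 (−)-epigallocatechin 3-O-gallate (EGCG)
Product: 8 (−)-epicatechin-(4β→8)-(−)-epigallocatechin 3-O-gallate (target CNP0246304.2), via quinone methide 7 (not isolated)
Conditions: 6 (4 equiv), HCl (0.1 M) in MeOH, N2, 30 °C, 1 h; NaHCO3; Sephadex LH-20 then RP-HPLC (excess 6 recovered)
Reagents that add atoms: none
Why: Acid-catalysed SN1 Friedel–Crafts flavan-4-ylation (the biomimetic proanthocyanidin condensation), in which 5 ionises to 7 and C8 of ring A of 6, the most nucleophilic carbon of a free flavan-3-ol, attacks C4 from the β face, trans to the 3-OH and anti to the 2-aryl group, setting C4 as R, while the excess of 6 keeps the product from reacting with 7.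

## Compound list

1 | (−)-epicatechin; (2R,3R)-2-(3,4-dihydroxyphenyl)chromane-3,5,7-triol | O[C@@H]1Cc2c(O)cc(O)cc2O[C@@H]1c1ccc(O)c(O)c1 | starting material
2 | (−)-epicatechin 3',4'-O-phenylboronate; (2R,3R)-2-(2-phenyl-1,3,2-benzodioxaborol-5-yl)chromane-3,5,7-triol | O[C@@H]1Cc2c(O)cc(O)cc2O[C@@H]1c1ccc2OB(c3ccccc3)Oc2c1 | intermediate
3 | ring A para-quinone methide of 2; (2R,3R)-3,5-dihydroxy-2-(2-phenyl-1,3,2-benzodioxaborol-5-yl)-2,3-dihydro-7H-chromen-7-one (C4=C4a alkene, C7 ketone) | O=C1C=C(O)C2=C[C@@H](O)[C@@H](c3ccc4OB(c5ccccc5)Oc4c3)OC2=C1 | intermediate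
4 | 4β-methoxy-epicatechin 3',4'-O-phenylboronate; (2R,3R,4S)-4-methoxy-2-(2-phenyl-1,3,2-benzodioxaborol-5-yl)chromane-3,5,7-triol | CO[C@H]1c2c(O)cc(O)cc2O[C@H](c2ccc3OB(c4ccccc4)Oc3c2)[C@@H]1O | intermediate
5 | 4β-methoxy-(−)-epicatechin; (2R,3R,4S)-2-(3,4-dihydroxyphenyl)-4-methoxychromane-3,5,7-triol (2,3-cis, 3,4-trans) | CO[C@H]1c2c(O)cc(O)cc2O[C@H](c2ccc(O)c(O)c2)[C@@H]1O | intermediate
6 | (−)-epigallocatechin 3-O-gallate (EGCG); (2R,3R)-5,7-dihydroxy-2-(3,4,5-trihydroxyphenyl)chroman-3-yl 3,4,5-trihydroxybenzoate | O=C(O[C@@H]1Cc2c(O)cc(O)cc2O[C@@H]1c1cc(O)c(O)c(O)c1)c1cc(O)c(O)c(O)c1 | starting material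
7 | ring A para-quinone methide of epicatechin (reacts as its O-protonated C4 cation); (2R,3R)-2-(3,4-dihydroxyphenyl)-3,5-dihydroxy-2,3-dihydro-7H-chromen-7-one | O=C1C=C(O)C2=C[C@@H](O)[C@@H](c3ccc(O)c(O)c3)OC2=C1 | intermediate
8 | (−)-epicatechin-(4β→8)-(−)-epigallocatechin 3-O-gallate; (2R,3R)-8-[(2R,3R,4R)-2-(3,4-dihydroxyphenyl)-3,5,7-trihydroxychroman-4-yl]-5,7-dihydroxy-2-(3,4,5-trihydroxyphenyl)chroman-3-yl 3,4,5-trihydroxybenzoate | O=C(O[C@@H]1Cc2c(O)cc(O)c([C@H]3c4c(O)cc(O)cc4O[C@H](c4ccc(O)c(O)c4)[C@@H]3O)c2O[C@@H]1c1cc(O)c(O)c(O)c1)c1cc(O)c(O)c(O)c1 | target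

## Step count and risks

Total steps: 3. Longest linear sequence: 3 (1 → 2 → 5 → 8).

**Step 2 (the new C4–H oxygenation).** Risks: the boronate may slip off in the presence of methanol and expose the catechol to DDQ; quinone methide 3 may be captured by ring A of unreacted 2, giving oligomers; over-oxidation may give the 4-ketone. The fallback uses known chemistry throughout, sets out from 1 (with 6 as partner) and comes back to the route at 8.
- Benzylation of the four phenols of 1 (BnBr, K2CO3, DMF) gives 5,7,3',4'-tetra-O-benzyl-(−)-epicatechin F1.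
- The established DDQ oxidation in CH2Cl2 with 2-ethoxyethanol converts it into 4β-(2-ethoxyethoxy)-5,7,3',4'-tetra-O-benzylepicatechin F2.
- In parallel 6 is perbenzylated (BnBr, K2CO3, DMF) to octa-O-benzyl-EGCG F3.
- F2 and F3 (3 equiv) are joined with catalytic TMSOTf in CH2Cl2 at −40 °C, which is C8-selective and 3,4-trans, to give the dodeca-O-benzyl dimer F4.
- Hydrogenolysis (H2, Pd(OH)2/C, THF/MeOH/H2O) removes the twelve benzyl groups and delivers 8.

**Step 3 (free-phenol coupling).** Risks: about a quarter of the 4β→6 regioisomer is expected; the product can add to 7 to give a trimer; the acid can reopen the interflavan bond or slowly methanolyse the gallate on long exposure. The fallback sets out from 5 and comes back at 8.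
- 5 is exchanged at C4 with benzyl mercaptan and a little AcOH in EtOH (thiolysis-type substitution, β face) to give the bench-stable donor 4β-benzylthio-(−)-epicatechin F5.
- F5 and 6 (4 equiv) are coupled by thiophilic activation with AgBF4 in THF at 0 °C. This is aprotic and irreversible, with no methanol or mineral acid, so there is no scrambling and the product is simpler to separate.

**Step 1 (boronate mask).** Risks: esterification may be incomplete, or the ester may hydrolyse on handling, leaving free catechol that DDQ would turn into ortho-quinone. The fallback replaces the labile boron mask by a covalent ketal removed at the end; it sets out from 1 and comes back at 8.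
- 1 is heated with dichlorodiphenylmethane in diphenyl ether (170 °C) to give 3',4'-O-diphenylmethylene-(−)-epicatechin F6.
- DDQ/MeOH as in step 2 gives 4β-methoxy-3',4'-O-diphenylmethylene-epicatechin F7.
- Coupling with 6 in methanolic HCl as in step 3 gives the 3',4'-O-diphenylmethylene dimer F8.
- H2 over Pd/C in THF/MeOH cleaves the ketal (diphenylmethane is lost) and gives 8.

## Further compounds

F1 | step 2 | 5,7,3',4'-tetra-O-benzyl-(−)-epicatechin (2R,3R) | O[C@@H]1Cc2c(OCc3ccccc3)cc(OCc3ccccc3)cc2O[C@@H]1c1ccc(OCc2ccccc2)c(OCc2ccccc2)c1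
F2 | step 2 | 4β-(2-ethoxyethoxy)-5,7,3',4'-tetra-O-benzylepicatechin (2,3-cis, 3,4-trans) | CCOCCO[C@H]1c2c(OCc3ccccc3)cc(OCc3ccccc3)cc2O[C@H](c2ccc(OCc3ccccc3)c(OCc3ccccc3)c2)[C@@H]1O
F3 | step 2 | octa-O-benzyl-(−)-epigallocatechin 3-O-gallate (2R,3R) | O=C(O[C@@H]1Cc2c(OCc3ccccc3)cc(OCc3ccccc3)cc2O[C@@H]1c1cc(OCc2ccccc2)c(OCc2ccccc2)c(OCc2ccccc2)c1)c1cc(OCc2ccccc2)c(OCc2ccccc2)c(OCc2ccccc2)c1
F4 | step 2 | dodeca-O-benzyl epicatechin-(4β→8)-epigallocatechin 3-O-gallate (all phenols benzylated, upper 3-OH free) | O=C(O[C@@H]1Cc2c(OCc3ccccc3)cc(OCc3ccccc3)c([C@H]3c4c(OCc5ccccc5)cc(OCc5ccccc5)cc4O[C@H](c4ccc(OCc5ccccc5)c(OCc5ccccc5)c4)[C@@H]3O)c2O[C@@H]1c1cc(OCc2ccccc2)c(OCc2ccccc2)c(OCc2ccccc2)c1)c1cc(OCc2ccccc2)c(OCc2ccccc2)c(OCc2ccccc2)c1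
F5 | step 3 | 4β-benzylthio-(−)-epicatechin (2,3-cis, 3,4-trans) | c1ccccc1CS[C@H]1c2c(O)cc(O)cc2O[C@H](c2ccc(O)c(O)c2)[C@@H]1O
F6 | step 1 | 3',4'-O-diphenylmethylene-(−)-epicatechin; (2R,3R)-2-(2,2-diphenyl-1,3-benzodioxol-5-yl)chromane-3,5,7-triol | O[C@@H]1Cc2c(O)cc(O)cc2O[C@@H]1c1ccc2OC(c3ccccc3)(c3ccccc3)Oc2c1
F7 | step 1 | 4β-methoxy-3',4'-O-diphenylmethylene-epicatechin (2R,3R,4S) | CO[C@H]1c2c(O)cc(O)cc2O[C@H](c2ccc3OC(c4ccccc4)(c4ccccc4)Oc3c2)[C@@H]1O
F8 | step 1 | 3',4'-O-diphenylmethylene derivative (upper unit ring B) of epicatechin-(4β→8)-epigallocatechin 3-O-gallate | O=C(O[C@@H]1Cc2c(O)cc(O)c([C@H]3c4c(O)cc(O)cc4O[C@H](c4ccc5OC(c6ccccc6)(c6ccccc6)Oc5c4)[C@@H]3O)c2O[C@@H]1c1cc(O)c(O)c(O)c1)c1cc(O)c(O)c(O)c1
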